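**Retrosynthetic overview**
1. The target is a 3,3''-biflavanone. Both C rings are 2,3-cis, with configuration (2R,3R,2''R,3''R). The last operation only frees O5 and O7 (benzyl) and the chelated O5'' (methyl).
2. Key disconnection: C4–C4a of unit 1 and, in the same operation, C4''–C4a'' of unit 2. Both chromanone C rings close at once from an open-chain bis(β-aryloxy)succinic bis(dimethylamide) by electrophilic amide activation.
3. Enabling feature: in ring A of unit 1, C4a is ortho to O1, ortho to O5 and para to O7. O5 and O7 carry the same group, so the two carbons ortho to O1 (C4a and C8) are equivalent. The most nucleophilic site is therefore also the only one the C4 carbonyl can reach. Ring A of unit 2 is kept equally symmetric (two OMe) until the end.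
4. The C2–C3–C3''–C2'' tetrad has the configuration of an exo,exo-2,6-diaryl-3,7-dioxabicyclo[3.3.0]octane-4,8-dione. Its lactone oxygens are O1 and O1'' and stay on C2 and C2'' (O-arylation with retention). Opening the two lactones one after the other lets two different A rings enter.
5. The bislactone comes from oxidative enolate homocoupling (C3–C3'') of an acyl oxazolidinone, followed by double benzylic oxidative lactonisation. Ring order: two temporary lactone rings, both opened again, then the two C rings together. Rings A and B are bought.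

Key step: step 9

Remark: flavonoid numbering is used throughout, also for open-chain precursors. Unprimed locants belong to unit 1 (the 5,7-dihydroxy half) and doubly primed ones to unit 2 (the 5-hydroxy-7-methoxy half). Compounds 1, 2, 8 and 11 are taken as catalogue compounds.

**Step 1**
Reactants: 1 (R)-4-isopropyl-1,3-oxazolidin-2-one; 2 3-(4-methoxyphenyl)propanoyl chloride
Product: 3 (R)-4-isopropyl-3-[3-(4-methoxyphenyl)propanoyl]-1,3-oxazolidin-2-one
Conditions: n-BuLi, THF, −78 °C; then 2, −78 → 0 °C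
Reagents that add atoms: none
Why: N-acylation of the lithiated oxazolidinone with an acid chloride is the standard way to load this auxiliary and leaves its stereocentre untouched.

**Step 2**
Reactants: 3 (two molecules)
Product: 4 (2S,3S)-1,4-bis[(4R)-4-isopropyl-2-oxo-1,3-oxazolidin-3-yl]-2,3-bis(4-methoxybenzyl)butane-1,4-dione
Conditions: LiN(iPr)2, THF, −78 °C; then TiCl4, −78 → 0 °C
Reagents that add atoms: none
Why: Oxidative enolate homocoupling (two nucleophilic α-carbons joined after one-electron oxidation by tetravalent titanium, which ends as trivalent titanium) has close precedent for 3-arylpropanoyl oxazolidinones; each chelated Z-enolate reacts on the face away from its isopropyl group, so the auxiliary sets both C3 and C3'' and the twofold-symmetric (S,S) dimer should prevail over the meso form.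

**Step 3**
Reactants: 4
Product: 5 (2S,3S)-2,3-bis(4-methoxybenzyl)butanedioic acid
Conditions: LiOH, H2O2, THF–H2O, 0 °C; then Na2SO3; then HCl to pH 2
Reagents that add atoms: hydrogen peroxide (acting as LiOOH), OO
Why: Hydroperoxide cleavage of N-acyl oxazolidinones attacks the exocyclic carbonyl selectively and is too weakly basic to epimerise C3 or C3'', and the auxiliary is recovered.

**Step 4**
Reactants: 5
Product: 6 (1R,2R,5R,6R)-2,6-bis(4-methoxyphenyl)-3,7-dioxabicyclo[3.3.0]octane-4,8-dione (cis-fused; both aryl groups exo)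
Conditions: DDQ (2.4 equiv), 4 Å MS, ClCH2CH2Cl, 60 °C
Reagents that add atoms: none
Why: In this benzylic oxidative lactonisation DDQ takes a hydride from each 4-methoxybenzylic CH2 and the γ-carboxyl group traps the cation (5-exo); only the cis-fused bicycle can form from the (S,S) acid, and each aryl group takes the exo (convex) position trans to the neighbouring acyl carbon, which reversible ionisation of the benzylic C–O bond also favours, so C3 and C3'' set C2 and C2'' (the descriptors at C3 and C3'' change to R only because the priorities change).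

**Step 5**
Reactants: 6
Product: 7 (2R,3R,4R)-4-[(R)-hydroxy(4-methoxyphenyl)methyl]-2-(4-methoxyphenyl)-N,N-dimethyl-5-oxotetrahydrofuran-3-carboxamide
Conditions: Me2NH (1.0 equiv, 2 M in THF), THF, −20 → 0 °C
Reagents that add atoms: dimethylamine, CNC
Why: In this lactone aminolysis the two carbonyl groups of 6 are homotopic, so either gives 7; the remaining lactone is monocyclic, more hindered and no longer activated by the bicyclic frame, so one equivalent should stop after the first opening, and only the acyl–O bond breaks, so C2 keeps its configuration.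

**Step 6**
Reactants: 7; 8 [3,5-bis(benzyloxy)phenyl]boronic acid
Product: 9 (2R,3R,4R)-4-[(R)-[3,5-bis(benzyloxy)phenoxy](4-methoxyphenyl)methyl]-2-(4-methoxyphenyl)-N,N-dimethyl-5-oxotetrahydrofuran-3-carboxamide
Conditions: 8 (3 equiv), Cu(OAc)2 (20 mol %), DMAP, 4 Å MS, O2 (1 atm), CH2Cl2, rt
Reagents that add atoms: none
Why: In this Chan–Lam O-arylation of a secondary alcohol the alkoxide and the aryl group meet on copper, and C(aryl)–O reductive elimination from trivalent copper leaves the C2–O bond and hence (R)-C2 untouched; the near-neutral medium at room temperature spares the β-hydroxy lactone (no retro-aldol, no elimination), and the tertiary amide keeps the hydroxyl group from relactonising.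

**Step 7**
Reactants: 9
Product: 10 (2R,3R)-2-[(R)-[3,5-bis(benzyloxy)phenoxy](4-methoxyphenyl)methyl]-3-[(R)-hydroxy(4-methoxyphenyl)methyl]-N,N,N',N'-tetramethylbutanediamide
Conditions: AlMe3, Me2NH, CH2Cl2, 0 °C → rt; then aq. KNaC4H4O6
Reagents that add atoms: dimethylamine, CNC
Why: Aluminium-amide aminolysis opens hindered lactones completely because a strong Al–O bond forms; the reagent is too weakly basic to remove C3–H, so the β-aryloxide is not eliminated, and the C2''–O bond is not broken.

**Step 8**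
Reactants: 10; 11 (3,5-dimethoxyphenyl)boronic acid
Product: 12 (2R,3R)-2-[(R)-[3,5-bis(benzyloxy)phenoxy](4-methoxyphenyl)methyl]-3-[(R)-(3,5-dimethoxyphenoxy)(4-methoxyphenyl)methyl]-N,N,N',N'-tetramethylbutanediamide
Conditions: 11 (3 equiv), Cu(OAc)2 (20 mol %), DMAP, 4 Å MS, O2 (1 atm), CH2Cl2, rt
Reagents that add atoms: none
Why: This second Chan–Lam O-arylation works as in step 6, with retention at C2'' because only the O–H bond is replaced, and it brings in the second, differently substituted but again locally symmetric A ring.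

**Step 9**
Reactants: 12
Product: 15 (2R,3R,2''R,3''R)-5,7-bis(benzyloxy)-5'',7''-dimethoxy-2,2''-bis(4-methoxyphenyl)-3,3''-bichroman-4,4''-dione, via bis(O-triflyliminium) bis(triflate) 13 (not isolated), via bis(dimethyliminium) bis(triflate) 14 (not isolated)
Conditions: Tf2O (2.4 equiv), 2,6-di-tert-butyl-4-methylpyridine (5 equiv), CH2Cl2, −78 → 0 °C; then NaOAc–AcOH buffer (pH 5), THF–H2O, 0 °C → rt
Reagents that add atoms: water, O
Why: Tf2O turns each dimethylamide of 12 into an O-triflyliminium ion (13), whose carbon C4 (C4'') is attacked by the ring-A carbon ortho to O1 (O1''); loss of H+ to the hindered pyridine and of triflate gives the bis(iminium) salt 14, which the pH 5 buffer hydrolyses to the two ketones. The closest known reaction type is the intramolecular Vilsmeier–Haack cyclisation of Tf2O-activated tertiary amides onto tethered electron-rich arenes, the amide counterpart of the Friedel–Crafts route from 3-aryloxypropanoic acids to chroman-4-ones. Both C rings close in the 6-exo-trig mode (the C=N+ bond lies outside the forming ring), so the C4–C4a and C4''–C4a'' bonds are made in one operation and the open chain becomes the complete bichromanone skeleton. No stereocentre is created: C2, C3, C3'' and C2'' are carried over from 12 because no C2–O bond is touched, the medium never holds an acid stronger than the pyridinium salt, and the pyridine is too weak and too hindered to remove C3–H from 13 or 14 (no keteniminium, no enamine), so each ring keeps its 2,3-cis relation. Regioselectivity comes from the local symmetry of each 3,5-dioxygenated phenoxy ring (the two carbons ortho to O1 are equivalent and each is ortho, ortho and para to three oxygens), ring size from six- over seven-membered closure (each arene reaches its own β-carbonyl), and chemoselectivity from the fact that the free positions of the 4-methoxyphenyl rings next to C2 are meta to their methoxy group. Attack of the neighbouring amide oxygen on an activated carbonyl is reversible and only stores the electrophile.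

**Step 10**
Reactants: 15
Product: 16 target, (2R,3R,2''R,3''R)-5,7,5''-trihydroxy-7''-methoxy-2,2''-bis(4-methoxyphenyl)-3,3''-bichroman-4,4''-dione
Conditions: BCl3 (8 equiv), pentamethylbenzene (6 equiv), CH2Cl2, −78 → 0 °C; then MeOH, aq. NaHCO3
Reagents that add atoms: none
Why: In this Lewis-acid ether cleavage BCl3 with a cation scavenger removes aryl benzyl ethers at low temperature and, on warming, only the methyl ether whose oxygen (O5'') chelates boron together with the C4'' carbonyl, so O7''–Me and both 4-methoxyphenyl groups stay, and the base-free, cold medium should leave the four cis-related centres as they are.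

**Compound list**
1 | (R)-4-isopropyl-1,3-oxazolidin-2-one | CC(C)[C@@H]1COC(=O)N1 | starting material
2 | 3-(4-methoxyphenyl)propanoyl chloride | COc1ccc(CCC(=O)Cl)cc1 | starting material
3 | (R)-4-isopropyl-3-[3-(4-methoxyphenyl)propanoyl]-1,3-oxazolidin-2-one | COc1ccc(CCC(=O)N2[C@H](C(C)C)COC2=O)cc1 | intermediate
4 | (2S,3S)-1,4-bis[(4R)-4-isopropyl-2-oxo-1,3-oxazolidin-3-yl]-2,3-bis(4-methoxybenzyl)butane-1,4-dione | O=C([C@@H](Cc1ccc(OC)cc1)[C@H](Cc1ccc(OC)cc1)C(=O)N1[C@H](C(C)C)COC1=O)N1[C@H](C(C)C)COC1=O | intermediate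
5 | (2S,3S)-2,3-bis(4-methoxybenzyl)butanedioic acid | OC(=O)[C@@H](Cc1ccc(OC)cc1)[C@H](Cc1ccc(OC)cc1)C(=O)O | intermediate
6 | (1R,2R,5R,6R)-2,6-bis(4-methoxyphenyl)-3,7-dioxabicyclo[3.3.0]octane-4,8-dione | O=C1O[C@@H](c2ccc(OC)cc2)[C@H]2[C@@H]1[C@H](c1ccc(OC)cc1)OC2=O | intermediate
7 | (2R,3R,4R)-4-[(R)-hydroxy(4-methoxyphenyl)methyl]-2-(4-methoxyphenyl)-N,N-dimethyl-5-oxotetrahydrofuran-3-carboxamide | CN(C)C(=O)[C@@H]1[C@H]([C@@H](O)c2ccc(OC)cc2)C(=O)O[C@H]1c1ccc(OC)cc1 | intermediate
8 | [3,5-bis(benzyloxy)phenyl]boronic acid | OB(O)c1cc(OCc2ccccc2)cc(OCc2ccccc2)c1 | starting material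
9 | (2R,3R,4R)-4-[(R)-[3,5-bis(benzyloxy)phenoxy](4-methoxyphenyl)methyl]-2-(4-methoxyphenyl)-N,N-dimethyl-5-oxotetrahydrofuran-3-carboxamide | CN(C)C(=O)[C@@H]1[C@H]([C@@H](Oc2cc(OCc3ccccc3)cc(OCc3ccccc3)c2)c2ccc(OC)cc2)C(=O)O[C@H]1c1ccc(OC)cc1 | intermediate
10 | (2R,3R)-2-[(R)-[3,5-bis(benzyloxy)phenoxy](4-methoxyphenyl)methyl]-3-[(R)-hydroxy(4-methoxyphenyl)methyl]-N,N,N',N'-tetramethylbutanediamide | CN(C)C(=O)[C@@H]([C@@H](Oc1cc(OCc2ccccc2)cc(OCc2ccccc2)c1)c1ccc(OC)cc1)[C@H]([C@@H](O)c1ccc(OC)cc1)C(=O)N(C)C | intermediate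
11 | (3,5-dimethoxyphenyl)boronic acid | COc1cc(OC)cc(B(O)O)c1 | starting material
12 | (2R,3R)-2-[(R)-[3,5-bis(benzyloxy)phenoxy](4-methoxyphenyl)methyl]-3-[(R)-(3,5-dimethoxyphenoxy)(4-methoxyphenyl)methyl]-N,N,N',N'-tetramethylbutanediamide | CN(C)C(=O)[C@@H]([C@@H](Oc1cc(OCc2ccccc2)cc(OCc2ccccc2)c1)c1ccc(OC)cc1)[C@H]([C@@H](Oc1cc(OC)cc(OC)c1)c1ccc(OC)cc1)C(=O)N(C)C | intermediate
13 | bis(O-triflyliminium) bis(triflate) of 12 | C[N+](C)=C(OS(=O)(=O)C(F)(F)F)[C@@H]([C@@H](Oc1cc(OCc2ccccc2)cc(OCc2ccccc2)c1)c1ccc(OC)cc1)[C@H]([C@@H](Oc1cc(OC)cc(OC)c1)c1ccc(OC)cc1)C(OS(=O)(=O)C(F)(F)F)=[N+](C)C.[O-]S(=O)(=O)C(F)(F)F.[O-]S(=O)(=O)C(F)(F)F | intermediate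
14 | 4,4''-bis(dimethyliminium) bis(triflate) of 15 | COc1ccc([C@@H]2Oc3cc(OCc4ccccc4)cc(OCc4ccccc4)c3C(=[N+](C)C)[C@@H]2[C@H]2C(=[N+](C)C)c3c(OC)cc(OC)cc3O[C@H]2c2ccc(OC)cc2)cc1.[O-]S(=O)(=O)C(F)(F)F.[O-]S(=O)(=O)C(F)(F)F | intermediate
15 | (2R,3R,2''R,3''R)-5,7-bis(benzyloxy)-5'',7''-dimethoxy-2,2''-bis(4-methoxyphenyl)-3,3''-bichroman-4,4''-dione | COc1ccc([C@@H]2Oc3cc(OCc4ccccc4)cc(OCc4ccccc4)c3C(=O)[C@@H]2[C@H]2C(=O)c3c(OC)cc(OC)cc3O[C@H]2c2ccc(OC)cc2)cc1 | intermediate
16 | (2R,3R,2''R,3''R)-5,7,5''-trihydroxy-7''-methoxy-2,2''-bis(4-methoxyphenyl)-3,3''-bichroman-4,4''-dione | COc1ccc([C@@H]2Oc3cc(O)cc(O)c3C(=O)[C@@H]2[C@H]2C(=O)c3c(O)cc(OC)cc3O[C@H]2c2ccc(OC)cc2)cc1 | target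

Total step count: 10. Longest linear sequence: 10 steps (1 and 2 to 16).

**Steps most likely to fail**

**Step 9.**
- What may go wrong: α-deprotonation of the activated amides (keteniminium or enamine formation) would erase C3 and C3''. β-Elimination of an aryloxide, cyclodehydration of the two vicinal activated amides toward a diaminofuran, or sluggish hydrolysis of the hindered iminium ions would lower the return.
- Fallback: it sets out from 12 and comes back at 15. Cp2Zr(H)Cl (THF, rt) reduces both tertiary amides to the bis(aryl ether) butanedial F1. Pinnick oxidation (NaClO2, NaH2PO4, 2-methyl-2-butene, t-BuOH–H2O) then gives the bis(aryl ether) butanedioic acid F2. Finally (CF3CO)2O in CH2Cl2 at 0 °C closes both C rings by mixed-anhydride Friedel–Crafts acylation, the classical route from 3-aryloxypropanoic acids to chroman-4-ones.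

**Step 6 (the same event recurs in step 8).**
- What may go wrong: the hindered carbinol may form its copper alkoxide slowly. Protodeboronation and homocoupling of the boronic acid, or oxidation of the carbinol, could then outrun C–O bond formation.
- Fallback: it sets out from 7 and comes back at 9. The sodium alkoxide of 7 (NaH, DMF, 0 °C) displaces fluoride from 1,3-dibromo-5-fluorobenzene by nucleophilic aromatic substitution, again with the C2–O bond intact, to give the 3,5-dibromophenyl ether F3. Palladium-catalysed C–O coupling with benzyl alcohol (Pd2(dba)3, t-BuBrettPhos, Cs2CO3, toluene, 80 °C) then turns both C–Br bonds into benzyl ethers.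

**Step 10.**
- What may go wrong: the boron-complexed ketones may enolise or ionise at the C2–O1 bond (ring opening to a chalcone and reclosure). This would drain the cis centres toward trans. Cleavage of the chelated methyl ether may also stay incomplete at the temperature the stereocentres tolerate.
- Fallback: it avoids any Lewis acid, sets out from 10 and comes back at 16.
  - Chan–Lam coupling of 10 with a second portion of 8 gives the tetrabenzyl bis(amide) F4.
  - The conditions of step 9 take it through the tetrabenzyl bis(O-triflyliminium) salt F5 and the tetrabenzyl bis(iminium) salt F6 to the tetrabenzyl biflavanone F7.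
  - Hydrogenolysis (H2, Pd/C, EtOAc, rt) frees the twofold-symmetric tetraphenol F8.
  - Mitsunobu etherification with one equivalent of MeOH (PPh3, DIAD, THF, 0 °C) alkylates only the acidic, non-chelated 7-hydroxyl groups. These two are homotopic, so monoalkylation gives 16 whichever reacts, and unchanged F8 is returned to the reaction.

**Further compounds**
F1 | step 9 | (2R,3R)-2-[(R)-[3,5-bis(benzyloxy)phenoxy](4-methoxyphenyl)methyl]-3-[(R)-(3,5-dimethoxyphenoxy)(4-methoxyphenyl)methyl]butanedial | O=C[C@@H]([C@@H](Oc1cc(OCc2ccccc2)cc(OCc2ccccc2)c1)c1ccc(OC)cc1)[C@H]([C@@H](Oc1cc(OC)cc(OC)c1)c1ccc(OC)cc1)C=O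
F2 | step 9 | (2R,3R)-2-[(R)-[3,5-bis(benzyloxy)phenoxy](4-methoxyphenyl)methyl]-3-[(R)-(3,5-dimethoxyphenoxy)(4-methoxyphenyl)methyl]butanedioic acid | OC(=O)[C@@H]([C@@H](Oc1cc(OCc2ccccc2)cc(OCc2ccccc2)c1)c1ccc(OC)cc1)[C@H]([C@@H](Oc1cc(OC)cc(OC)c1)c1ccc(OC)cc1)C(=O)O
F3 | step 6 | (2R,3R,4R)-4-[(R)-(3,5-dibromophenoxy)(4-methoxyphenyl)methyl]-2-(4-methoxyphenyl)-N,N-dimethyl-5-oxotetrahydrofuran-3-carboxamide | CN(C)C(=O)[C@@H]1[C@H]([C@@H](Oc2cc(Br)cc(Br)c2)c2ccc(OC)cc2)C(=O)O[C@H]1c1ccc(OC)cc1
F4 | step 10 | (2R,3R)-2,3-bis[(R)-[3,5-bis(benzyloxy)phenoxy](4-methoxyphenyl)methyl]-N,N,N',N'-tetramethylbutanediamide | CN(C)C(=O)[C@@H]([C@@H](Oc1cc(OCc2ccccc2)cc(OCc2ccccc2)c1)c1ccc(OC)cc1)[C@H]([C@@H](Oc1cc(OCc2ccccc2)cc(OCc2ccccc2)c1)c1ccc(OC)cc1)C(=O)N(C)C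
F5 | step 10 | bis(O-triflyliminium) bis(triflate) of F4 | C[N+](C)=C(OS(=O)(=O)C(F)(F)F)[C@@H]([C@@H](Oc1cc(OCc2ccccc2)cc(OCc2ccccc2)c1)c1ccc(OC)cc1)[C@H]([C@@H](Oc1cc(OCc2ccccc2)cc(OCc2ccccc2)c1)c1ccc(OC)cc1)C(OS(=O)(=O)C(F)(F)F)=[N+](C)C.[O-]S(=O)(=O)C(F)(F)F.[O-]S(=O)(=O)C(F)(F)F
F6 | step 10 | 4,4''-bis(dimethyliminium) bis(triflate) of F7 | COc1ccc([C@@H]2Oc3cc(OCc4ccccc4)cc(OCc4ccccc4)c3C(=[N+](C)C)[C@@H]2[C@H]2C(=[N+](C)C)c3c(OCc4ccccc4)cc(OCc4ccccc4)cc3O[C@H]2c2ccc(OC)cc2)cc1.[O-]S(=O)(=O)C(F)(F)F.[O-]S(=O)(=O)C(F)(F)F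
F7 | step 10 | (2R,3R,2''R,3''R)-5,7,5'',7''-tetrakis(benzyloxy)-2,2''-bis(4-methoxyphenyl)-3,3''-bichroman-4,4''-dione | COc1ccc([C@@H]2Oc3cc(OCc4ccccc4)cc(OCc4ccccc4)c3C(=O)[C@@H]2[C@H]2C(=O)c3c(OCc4ccccc4)cc(OCc4ccccc4)cc3O[C@H]2c2ccc(OC)cc2)cc1
F8 | step 10 | (2R,3R,2''R,3''R)-5,7,5'',7''-tetrahydroxy-2,2''-bis(4-methoxyphenyl)-3,3''-bichroman-4,4''-dione | COc1ccc([C@@H]2Oc3cc(O)cc(O)c3C(=O)[C@@H]2[C@H]2C(=O)c3c(O)cc(O)cc3O[C@H]2c2ccc(OC)cc2)cc1
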